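## Retrosynthetic overview

1. Target ⇐ protected macrocyclic 5-ylidene-butenolide: angelate at C6, acetates at C2/C13 and PMB removal at C15 are left to the end.
2. C8=C9 ⇐ E1cB loss of a C9 mesylate inside the ten-membered ring; ten-membered carbocycle ⇐ ring-closing metathesis forming the trisubstituted C3=C4 alkene.
3. C8–C9 ⇐ intermolecular vinylogous Mukaiyama aldol of a 2-silyloxyfuran (C5–C8, C11–C13, C15) with an α-silyloxy aldehyde (C9, C10, C14, C1–C3); this is the convergent step.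
4. Both fragments ⇐ one 2-(PMB-oxymethyl)allylstannane by Keck asymmetric carbonyl allylation (sets C6 and C2); C10 ⇐ Sharpless epoxidation and hydride opening.
5. Ring order: furan (purchased) → butenolide (before coupling) → ten-membered carbocycle (after coupling).

Convention and assumption (one line): germacranolide locants are used (ring C1–C10 with C2 = CHOAc, C3=C4, C6 = CHOAng, C10 = C(OH)CH3; lactone C11–C13 with C12 = C=O and C13 = CH2OAc; C14 = CH3 on C10; C15 = CH2OH on C4), and the target is taken as drawn by the SMILES, i.e. (2S,6S,10R) with both ring alkenes E by CIP (ring carbons cis).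

## Route

Step 1
Reactants: 1 3-chloro-2-(chloromethyl)prop-1-ene (3 equiv); 2 4-methoxybenzyl alcohol
Product: 3 1-({[2-(chloromethyl)prop-2-en-1-yl]oxy}methyl)-4-methoxybenzene
Conditions: NaH, THF, 0 °C → rt
Reagents that add atoms: none
Why: Williamson ether synthesis, with the excess of the symmetrical dichloride suppressing double substitution.

Step 2
Reactants: 3 1-({[2-(chloromethyl)prop-2-en-1-yl]oxy}methyl)-4-methoxybenzene
Product: 5 tributyl(2-{[(4-methoxybenzyl)oxy]methyl}prop-2-en-1-yl)stannane, via allylic Grignard reagent 4 (not isolated)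
Conditions: Mg turnings, Bu3SnCl, THF, 0 °C → rt
Reagents that add atoms: tributyltin chloride, CCCC[Sn](Cl)(CCCC)CCCC
Why: Barbier-type stannylation in which the allylic Grignard reagent is trapped by Bu3SnCl as it forms; both allyl termini are equivalent so there is no regiochemical issue.

Step 3
Reactants: 6 diethyl furan-3,4-dicarboxylate
Product: 7 furan-3,4-diyldimethanol
Conditions: LiAlH4, THF, 0 °C → rt; Fieser work-up
Reagents that add atoms: none
Why: LiAlH4 ester reduction gives the symmetrical diol that already carries the future C13 and C6 carbons.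

Step 4
Reactants: 7 furan-3,4-diyldimethanol
Product: 8 [4-({[tert-butyl(dimethyl)silyl]oxy}methyl)furan-3-yl]methanol
Conditions: NaH (1.0 equiv), THF, 0 °C; TBSCl (1.0 equiv)
Reagents that add atoms: tert-butyldimethylsilyl chloride, CC(C)(C)[Si](C)(C)Cl
Why: Monosilylation of a symmetrical diol through its monosodium alkoxide desymmetrises the two hydroxymethyl groups.

Step 5
Reactants: 8 [4-({[tert-butyl(dimethyl)silyl]oxy}methyl)furan-3-yl]methanol
Product: 11 [4-({[tert-butyl(dimethyl)silyl]oxy}methyl)-2-(trimethylsilyl)furan-3-yl]methanol, via dilithiated furylmethanolate 9 (not isolated), via bis-trimethylsilyl intermediate 10 (not isolated)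
Conditions: n-BuLi (2.2 equiv), THF, −78 → 0 °C; Me3SiCl (2.5 equiv), −78 °C → rt; then K2CO3 (cat.), MeOH, rt
Reagents that add atoms: chlorotrimethylsilane, C[Si](C)(C)Cl
Why: Alkoxide-directed ortho-lithiation places lithium on the furan α-carbon next to CH2OLi (the bulky silyl ether side does not direct), C-silylation marks that carbon as the future C12, and the transient O–SiMe3 ether is methanolysed.

Step 6
Reactants: 11 [4-({[tert-butyl(dimethyl)silyl]oxy}methyl)-2-(trimethylsilyl)furan-3-yl]methanol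
Product: 12 tert-butyl{[4-({[tert-butyl(dimethyl)silyl]oxy}methyl)-2-(trimethylsilyl)furan-3-yl]methoxy}diphenylsilane
Conditions: TBDPSCl, imidazole, DMF, rt
Reagents that add atoms: tert-butyl(chloro)diphenylsilane, CC(C)(C)[Si](Cl)(c1ccccc1)c1ccccc1
Why: Imidazole-mediated silylation protects the C13 oxygen with an acid-stable silyl ether.

Step 7
Reactants: 12 tert-butyl{[4-({[tert-butyl(dimethyl)silyl]oxy}methyl)-2-(trimethylsilyl)furan-3-yl]methoxy}diphenylsilane
Product: 13 [4-({[tert-butyl(diphenyl)silyl]oxy}methyl)-5-(trimethylsilyl)furan-3-yl]methanol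
Conditions: PPTS (cat.), MeOH, rt
Reagents that add atoms: none
Why: Acid-catalysed methanolysis cleaves the primary TBS ether selectively while the TBDPS ether and the C–SiMe3 bond survive.

Step 8
Reactants: 13 [4-({[tert-butyl(diphenyl)silyl]oxy}methyl)-5-(trimethylsilyl)furan-3-yl]methanol
Product: 14 4-({[tert-butyl(diphenyl)silyl]oxy}methyl)-5-(trimethylsilyl)furan-3-carbaldehyde
Conditions: activated MnO2 (excess), CH2Cl2, rt
Reagents that add atoms: none
Why: MnO2 oxidation of the furylic (benzylic-type) alcohol stops cleanly at the aldehyde (C6).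

Step 9
Reactants: 14 4-({[tert-butyl(diphenyl)silyl]oxy}methyl)-5-(trimethylsilyl)furan-3-carbaldehyde; 5 tributyl(2-{[(4-methoxybenzyl)oxy]methyl}prop-2-en-1-yl)stannane
Product: 15 (1S)-1-[4-({[tert-butyl(diphenyl)silyl]oxy}methyl)-5-(trimethylsilyl)furan-3-yl]-3-{[(4-methoxybenzyl)oxy]methyl}but-3-en-1-ol
Conditions: (S)-BINOL (20 mol%), Ti(OiPr)4 (10 mol%), 4 Å MS, CH2Cl2, −20 °C, 72 h; aq. NaHCO3
Reagents that add atoms: none
Why: Keck asymmetric carbonyl allylation, in which the (S)-BINOL–titanium catalyst directs the allylstannane to the Si face of the aldehyde and so sets C6 as S.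

Step 10
Reactants: 15 (1S)-1-[4-({[tert-butyl(diphenyl)silyl]oxy}methyl)-5-(trimethylsilyl)furan-3-yl]-3-{[(4-methoxybenzyl)oxy]methyl}but-3-en-1-ol
Product: 16 tert-butyl{[4-[(1S)-3-{[(4-methoxybenzyl)oxy]methyl}-1-[(triethylsilyl)oxy]but-3-en-1-yl]-2-(trimethylsilyl)furan-3-yl]methoxy}diphenylsilane
Conditions: Et3SiCl, imidazole, DMF, 0 °C
Reagents that add atoms: chlorotriethylsilane, CC[Si](Cl)(CC)CC
Why: Silylation gives a C6 triethylsilyl ether that can later be removed selectively in the presence of the TBS and TBDPS ethers.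

Step 11
Reactants: 16 tert-butyl{[4-[(1S)-3-{[(4-methoxybenzyl)oxy]methyl}-1-[(triethylsilyl)oxy]but-3-en-1-yl]-2-(trimethylsilyl)furan-3-yl]methoxy}diphenylsilane
Product: 18 3-({[tert-butyl(diphenyl)silyl]oxy}methyl)-5-hydroxy-4-[(1S)-3-{[(4-methoxybenzyl)oxy]methyl}-1-[(triethylsilyl)oxy]but-3-en-1-yl]furan-2(5H)-one (C5 epimers), via furan endoperoxide 17 (not isolated)
Conditions: O2, hν (visible), tetraphenylporphyrin (cat.), CH2Cl2, −78 °C; aqueous work-up
Reagents that add atoms: dioxygen, O=O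
Why: Singlet-oxygen [4+2] photooxygenation of the 2-silylfuran, where the silyl-bearing carbon becomes the lactone carbonyl (C12), gives the γ-hydroxybutenolide regiospecifically and leaves the 1,1-disubstituted alkene untouched.

Step 12
Reactants: 18 3-({[tert-butyl(diphenyl)silyl]oxy}methyl)-5-hydroxy-4-[(1S)-3-{[(4-methoxybenzyl)oxy]methyl}-1-[(triethylsilyl)oxy]but-3-en-1-yl]furan-2(5H)-one
Product: 20 3-({[tert-butyl(diphenyl)silyl]oxy}methyl)-4-[(1S)-3-{[(4-methoxybenzyl)oxy]methyl}-1-[(triethylsilyl)oxy]but-3-en-1-yl]furan-2(5H)-one, via sodium hydroxy-carboxylate 19 (not isolated)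
Conditions: NaBH4, MeOH, 0 °C; then 1 M HCl to pH 3–4, 0 °C
Reagents that add atoms: none
Why: Borohydride reduction of the ring-opened aldehyde tautomer of the pseudo-acid followed by relactonisation of the cis-hydroxy acid gives the butenolide with C8 as CH2.

Step 13
Reactants: 20 3-({[tert-butyl(diphenyl)silyl]oxy}methyl)-4-[(1S)-3-{[(4-methoxybenzyl)oxy]methyl}-1-[(triethylsilyl)oxy]but-3-en-1-yl]furan-2(5H)-one
Product: 21 tert-butyl({3-({[tert-butyl(diphenyl)silyl]oxy}methyl)-4-[(1S)-3-{[(4-methoxybenzyl)oxy]methyl}-1-[(triethylsilyl)oxy]but-3-en-1-yl]furan-2-yl}oxy)dimethylsilane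
Conditions: TBSOTf, Et3N, CH2Cl2, 0 °C; used directly after filtration
Reagents that add atoms: tert-butyldimethylsilyl trifluoromethanesulfonate, CC(C)(C)[Si](C)(C)OS(=O)(=O)C(F)(F)F
Why: Soft enolisation and O-silylation convert the butenolide into the aromatic 2-silyloxyfuran, the nucleophile for the vinylogous Mukaiyama aldol.

Step 14
Reactants: 22 acrolein (prop-2-enal, freshly distilled); 5 tributyl(2-{[(4-methoxybenzyl)oxy]methyl}prop-2-en-1-yl)stannane
Product: 23 (3S)-5-{[(4-methoxybenzyl)oxy]methyl}hexa-1,5-dien-3-ol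
Conditions: (S)-BINOL (20 mol%), Ti(OiPr)4 (10 mol%), 4 Å MS, CH2Cl2, −20 °C, 72 h; aq. NaHCO3
Reagents that add atoms: none
Why: Keck asymmetric carbonyl allylation (1,2-addition, Si face) sets C2 as S with the same catalyst enantiomer as in step 9.

Step 15
Reactants: 23 (3S)-5-{[(4-methoxybenzyl)oxy]methyl}hexa-1,5-dien-3-ol
Product: 24 tert-butyl{[(3S)-5-{[(4-methoxybenzyl)oxy]methyl}hexa-1,5-dien-3-yl]oxy}dimethylsilane
Conditions: TBSCl, imidazole, DMF, rt
Reagents that add atoms: tert-butyldimethylsilyl chloride, CC(C)(C)[Si](C)(C)Cl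
Why: Silyl protection of the C2 alcohol with a group that survives every step up to the late fluoride treatment.

Step 16
Reactants: 24 tert-butyl{[(3S)-5-{[(4-methoxybenzyl)oxy]methyl}hexa-1,5-dien-3-yl]oxy}dimethylsilane
Product: 25 (4S)-4-{[tert-butyl(dimethyl)silyl]oxy}-2-methylidenehex-5-en-1-ol
Conditions: DDQ, CH2Cl2/pH 7 buffer (10:1), 0 °C
Reagents that add atoms: none
Why: Oxidative cleavage of the PMB ether by DDQ frees the 2-substituted allylic alcohol needed for directed epoxidation.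

Step 17
Reactants: 25 (4S)-4-{[tert-butyl(dimethyl)silyl]oxy}-2-methylidenehex-5-en-1-ol
Product: 26 {(2R)-2-[(2S)-2-{[tert-butyl(dimethyl)silyl]oxy}but-3-en-1-yl]oxiran-2-yl}methanol
Conditions: Ti(OiPr)4 (10 mol%), D-(−)-diethyl tartrate (12 mol%), t-BuOOH, 4 Å MS, CH2Cl2, −20 °C
Reagents that add atoms: tert-butyl hydroperoxide, CC(C)(C)OO
Why: Sharpless asymmetric epoxidation of the allylic alcohol, where D-(−)-tartrate gives the (R)-epoxide (the sense that gives (R)-2-methylglycidol from methallyl alcohol), sets C10 under reagent control and leaves the non-allylic vinyl group alone.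

Step 18
Reactants: 26 {(2R)-2-[(2S)-2-{[tert-butyl(dimethyl)silyl]oxy}but-3-en-1-yl]oxiran-2-yl}methanol
Product: 27 (2R,4S)-4-{[tert-butyl(dimethyl)silyl]oxy}-2-methylhex-5-ene-1,2-diol
Conditions: LiAlH4, THF, 0 °C; Fieser work-up
Reagents that add atoms: none
Why: SN2 hydride opening at the unhindered epoxide CH2 creates the C14 methyl and the tertiary C10 alcohol without touching the stereocentre.

Step 19
Reactants: 27 (2R,4S)-4-{[tert-butyl(dimethyl)silyl]oxy}-2-methylhex-5-ene-1,2-diol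
Product: 28 (2R,4S)-4-{[tert-butyl(dimethyl)silyl]oxy}-2-methyl-1,2-bis[(triethylsilyl)oxy]hex-5-ene
Conditions: Et3SiOTf (2.5 equiv), 2,6-lutidine, CH2Cl2, −78 → 0 °C
Reagents that add atoms: triethylsilyl trifluoromethanesulfonate, CC[Si](CC)(CC)OS(=O)(=O)C(F)(F)F
Why: Silyl triflate silylation protects both the primary and the hindered tertiary hydroxyl.

Step 20
Reactants: 28 (2R,4S)-4-{[tert-butyl(dimethyl)silyl]oxy}-2-methyl-1,2-bis[(triethylsilyl)oxy]hex-5-ene
Product: 29 (2R,4S)-4-{[tert-butyl(dimethyl)silyl]oxy}-2-methyl-2-[(triethylsilyl)oxy]hex-5-enal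
Conditions: (COCl)2, DMSO, CH2Cl2, −78 → −40 °C; Et3N, → 0 °C
Reagents that add atoms: none
Why: Swern oxidation converts the primary triethylsilyl ether directly into the aldehyde while the tertiary TES and secondary TBS ethers stay, and the α-carbon is quaternary so it cannot epimerise.

Step 21
Reactants: 21 tert-butyl({3-({[tert-butyl(diphenyl)silyl]oxy}methyl)-4-[(1S)-3-{[(4-methoxybenzyl)oxy]methyl}-1-[(triethylsilyl)oxy]but-3-en-1-yl]furan-2-yl}oxy)dimethylsilane; 29 (2R,4S)-4-{[tert-butyl(dimethyl)silyl]oxy}-2-methyl-2-[(triethylsilyl)oxy]hex-5-enal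
Product: 30 3-({[tert-butyl(diphenyl)silyl]oxy}methyl)-5-[(2R,4S)-4-{[tert-butyl(dimethyl)silyl]oxy}-1-hydroxy-2-methyl-2-[(triethylsilyl)oxy]hex-5-en-1-yl]-4-[(1S)-3-{[(4-methoxybenzyl)oxy]methyl}-1-[(triethylsilyl)oxy]but-3-en-1-yl]furan-2(5H)-one (C8/C9 epimer mixture)
Conditions: BF3·OEt2 (1.2 equiv), CH2Cl2, −78 °C; aq. NaHCO3
Reagents that add atoms: none
Why: Vinylogous Mukaiyama aldol reaction in which C5 of the silyloxyfuran (C3 is blocked) attacks the BF3-activated aldehyde to form the C8–C9 bond; the two new stereocentres form unselectively but both are erased in step 23.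

Step 22
Reactants: 30 vinylogous aldol adduct (C8/C9 epimer mixture)
Product: 31 (2S,6S,10R)-2-[(tert-butyldimethylsilyl)oxy]-13-[(tert-butyldiphenylsilyl)oxy]-9-hydroxy-15-[(4-methoxybenzyl)oxy]-6,10-bis[(triethylsilyl)oxy]germacra-3,7(11)-dien-12,8-olide (3E by CIP with the ring carbons cis; C8/C9 epimers)
Conditions: second-generation Grubbs catalyst RuCl2(=CHPh)(PCy3)(1,3-dimesitylimidazolidin-2-ylidene) (15 mol% in three portions), toluene (1 mM), 80 °C, argon sparge
Reagents that add atoms: none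
Why: Ring-closing metathesis between the monosubstituted and the 1,1-disubstituted alkene closes the ten-membered ring, driven by loss of ethene, and ring strain enforces the cis ring alkene.

Step 23
Reactants: 31 macrocyclic C9 carbinol (C8/C9 epimers)
Product: 33 (2S,6S,10R)-2-[(tert-butyldimethylsilyl)oxy]-13-[(tert-butyldiphenylsilyl)oxy]-15-[(4-methoxybenzyl)oxy]-6,10-bis[(triethylsilyl)oxy]germacra-3,7(11),8-trien-12,8-olide (3E,8E), via C9 mesylate 32 (not isolated)
Conditions: MsCl, Et3N, CH2Cl2, 0 °C; then DBU, 0 °C → rt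
Reagents that add atoms: none
Why: Mesylation followed by E1cB elimination through the furanolate removes both temporary stereocentres, and the ten-membered ring holds C10 syn to C7 so the ring-cis (8E) enol lactone is expected.

Step 24
Reactants: 33 fully protected trienolide
Product: 34 (2S,6S,10R)-2-[(tert-butyldimethylsilyl)oxy]-13-[(tert-butyldiphenylsilyl)oxy]-6-hydroxy-15-[(4-methoxybenzyl)oxy]-10-[(triethylsilyl)oxy]germacra-3,7(11),8-trien-12,8-olide
Conditions: PPTS (0.2 equiv), MeOH/CH2Cl2 (1:1), 0 °C, monitored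
Reagents that add atoms: none
Why: Chemoselective acid-catalysed methanolysis removes the secondary TES ether faster than the hindered tertiary TES, the secondary TBS and the TBDPS ethers (partial loss of the C10 silyl group would be harmless because a tertiary alcohol is not acylated later).

Step 25
Reactants: 34 C6 alcohol; 35 angelic acid [(2Z)-2-methylbut-2-enoic acid]
Product: 37 (2S,6S,10R)-6-(angeloyloxy)-2-[(tert-butyldimethylsilyl)oxy]-13-[(tert-butyldiphenylsilyl)oxy]-15-[(4-methoxybenzyl)oxy]-10-[(triethylsilyl)oxy]germacra-3,7(11),8-trien-12,8-olide, via mixed anhydride 36 (not isolated)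
Conditions: 35, 2,4,6-trichlorobenzoyl chloride, Et3N, toluene, rt; then 34, 75 °C
Reagents that add atoms: none
Why: Yamaguchi-type esterification through the mixed anhydride without DMAP acylates the only free hydroxyl and avoids isomerisation of the angelate to the tiglate.

Step 26
Reactants: 37 C6 angelate
Product: 38 (2S,6S,10R)-6-(angeloyloxy)-2,10,13-trihydroxy-15-[(4-methoxybenzyl)oxy]germacra-3,7(11),8-trien-12,8-olide
Conditions: HF·pyridine, pyridine, THF, 0 °C → rt, 24–36 h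
Reagents that add atoms: none
Why: Buffered fluoride desilylation removes the TBS, TBDPS and tertiary TES groups together without touching the esters, the enol lactone or the PMB ether.

Step 27
Reactants: 38 triol
Product: 39 (2S,6S,10R)-2,13-diacetoxy-6-(angeloyloxy)-10-hydroxy-15-[(4-methoxybenzyl)oxy]germacra-3,7(11),8-trien-12,8-olide
Conditions: Ac2O, pyridine, DMAP (5 mol%), CH2Cl2, 0 °C
Reagents that add atoms: acetic anhydride, CC(=O)OC(C)=O
Why: Acetylation takes the primary C13 and secondary C2 hydroxyls while the tertiary C10 alcohol is too hindered to react under these mild conditions.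

Step 28
Reactants: 39 diacetate PMB ether
Product: 40 (2S,6S,10R)-2,13-diacetoxy-6-(angeloyloxy)-10,15-dihydroxygermacra-3,7(11),8-trien-12,8-olide (CNP0165707.1)
Conditions: DDQ, CH2Cl2/pH 7 buffer (10:1), 0 °C → rt
Reagents that add atoms: none
Why: Oxidative PMB cleavage under neutral conditions liberates the C15 allylic alcohol without acyl migration and completes the target.

## Compound list

1 | 3-chloro-2-(chloromethyl)prop-1-ene | C=C(CCl)CCl | starting material
2 | 4-methoxybenzyl alcohol | COc1ccc(CO)cc1 | starting material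
3 | 1-({[2-(chloromethyl)prop-2-en-1-yl]oxy}methyl)-4-methoxybenzene | C=C(CCl)COCc1ccc(OC)cc1 | intermediate
4 | chloro(2-{[(4-methoxybenzyl)oxy]methyl}prop-2-en-1-yl)magnesium (not isolated) | C=C(C[Mg]Cl)COCc1ccc(OC)cc1 | intermediate
5 | tributyl(2-{[(4-methoxybenzyl)oxy]methyl}prop-2-en-1-yl)stannane | C=C(C[Sn](CCCC)(CCCC)CCCC)COCc1ccc(OC)cc1 | intermediate
6 | diethyl furan-3,4-dicarboxylate | CCOC(=O)c1cocc1C(=O)OCC | starting material
7 | furan-3,4-diyldimethanol | OCc1cocc1CO | intermediate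
8 | [4-({[tert-butyl(dimethyl)silyl]oxy}methyl)furan-3-yl]methanol | OCc1cocc1CO[Si](C)(C)C(C)(C)C | intermediate
9 | dilithio derivative of 8: lithium alkoxide, C2-lithiated furan (not isolated) | [Li]OCc1c([Li])occ1CO[Si](C)(C)C(C)(C)C | intermediate
10 | C2-trimethylsilyl O-trimethylsilyl derivative of 8 (not isolated) | C[Si](C)(C)OCc1c([Si](C)(C)C)occ1CO[Si](C)(C)C(C)(C)C | intermediate
11 | [4-({[tert-butyl(dimethyl)silyl]oxy}methyl)-2-(trimethylsilyl)furan-3-yl]methanol | OCc1c([Si](C)(C)C)occ1CO[Si](C)(C)C(C)(C)C | intermediate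
12 | tert-butyl{[4-({[tert-butyl(dimethyl)silyl]oxy}methyl)-2-(trimethylsilyl)furan-3-yl]methoxy}diphenylsilane | CC(C)(C)[Si](OCc1c([Si](C)(C)C)occ1CO[Si](C)(C)C(C)(C)C)(c1ccccc1)c1ccccc1 | intermediate
13 | [4-({[tert-butyl(diphenyl)silyl]oxy}methyl)-5-(trimethylsilyl)furan-3-yl]methanol | OCc1coc([Si](C)(C)C)c1CO[Si](c1ccccc1)(c1ccccc1)C(C)(C)C | intermediate
14 | 4-({[tert-butyl(diphenyl)silyl]oxy}methyl)-5-(trimethylsilyl)furan-3-carbaldehyde | O=Cc1coc([Si](C)(C)C)c1CO[Si](c1ccccc1)(c1ccccc1)C(C)(C)C | intermediate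
15 | (1S)-1-[4-({[tert-butyl(diphenyl)silyl]oxy}methyl)-5-(trimethylsilyl)furan-3-yl]-3-{[(4-methoxybenzyl)oxy]methyl}but-3-en-1-ol | O[C@H](c1coc([Si](C)(C)C)c1CO[Si](c1ccccc1)(c1ccccc1)C(C)(C)C)CC(=C)COCc1ccc(OC)cc1 | intermediate
16 | triethylsilyl ether of 15 (1S) | CC[Si](CC)(CC)O[C@H](c1coc([Si](C)(C)C)c1CO[Si](c1ccccc1)(c1ccccc1)C(C)(C)C)CC(=C)COCc1ccc(OC)cc1 | intermediate
17 | 2,5-endoperoxide of furan 16 (not isolated; bridgehead configuration undefined) | CC[Si](CC)(CC)O[C@H](C1=C(CO[Si](c2ccccc2)(c2ccccc2)C(C)(C)C)C2([Si](C)(C)C)OOC1O2)CC(=C)COCc1ccc(OC)cc1 | intermediate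
18 | 3-({[tert-butyl(diphenyl)silyl]oxy}methyl)-5-hydroxy-4-[(1S)-3-{[(4-methoxybenzyl)oxy]methyl}-1-[(triethylsilyl)oxy]but-3-en-1-yl]furan-2(5H)-one (C5 epimers) | CC[Si](CC)(CC)O[C@H](C1=C(CO[Si](c2ccccc2)(c2ccccc2)C(C)(C)C)C(=O)OC1O)CC(=C)COCc1ccc(OC)cc1 | intermediate
19 | sodium (2E,4S)-2-({[tert-butyl(diphenyl)silyl]oxy}methyl)-3-(hydroxymethyl)-6-{[(4-methoxybenzyl)oxy]methyl}-4-[(triethylsilyl)oxy]hepta-2,6-dienoate, hydroxymethyl cis to carboxylate (not isolated) | CC[Si](CC)(CC)O[C@H](/C(CO)=C(\CO[Si](c1ccccc1)(c1ccccc1)C(C)(C)C)C(=O)[O-])CC(=C)COCc1ccc(OC)cc1.[Na+] | intermediate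
20 | 3-({[tert-butyl(diphenyl)silyl]oxy}methyl)-4-[(1S)-3-{[(4-methoxybenzyl)oxy]methyl}-1-[(triethylsilyl)oxy]but-3-en-1-yl]furan-2(5H)-one | CC[Si](CC)(CC)O[C@H](C1=C(CO[Si](c2ccccc2)(c2ccccc2)C(C)(C)C)C(=O)OC1)CC(=C)COCc1ccc(OC)cc1 | intermediate
21 | tert-butyl({3-({[tert-butyl(diphenyl)silyl]oxy}methyl)-4-[(1S)-3-{[(4-methoxybenzyl)oxy]methyl}-1-[(triethylsilyl)oxy]but-3-en-1-yl]furan-2-yl}oxy)dimethylsilane | CC[Si](CC)(CC)O[C@H](c1coc(O[Si](C)(C)C(C)(C)C)c1CO[Si](c1ccccc1)(c1ccccc1)C(C)(C)C)CC(=C)COCc1ccc(OC)cc1 | intermediate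
22 | acrolein (prop-2-enal) | C=CC=O | starting material
23 | (3S)-5-{[(4-methoxybenzyl)oxy]methyl}hexa-1,5-dien-3-ol | C=C[C@@H](O)CC(=C)COCc1ccc(OC)cc1 | intermediate
24 | tert-butyl{[(3S)-5-{[(4-methoxybenzyl)oxy]methyl}hexa-1,5-dien-3-yl]oxy}dimethylsilane | C=C[C@@H](O[Si](C)(C)C(C)(C)C)CC(=C)COCc1ccc(OC)cc1 | intermediate
25 | (4S)-4-{[tert-butyl(dimethyl)silyl]oxy}-2-methylidenehex-5-en-1-ol | C=C[C@@H](O[Si](C)(C)C(C)(C)C)CC(=C)CO | intermediate
26 | {(2R)-2-[(2S)-2-{[tert-butyl(dimethyl)silyl]oxy}but-3-en-1-yl]oxiran-2-yl}methanol | C=C[C@@H](O[Si](C)(C)C(C)(C)C)C[C@@]1(CO)CO1 | intermediate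
27 | (2R,4S)-4-{[tert-butyl(dimethyl)silyl]oxy}-2-methylhex-5-ene-1,2-diol | C=C[C@@H](O[Si](C)(C)C(C)(C)C)C[C@@](C)(O)CO | intermediate
28 | (2R,4S)-4-{[tert-butyl(dimethyl)silyl]oxy}-2-methyl-1,2-bis[(triethylsilyl)oxy]hex-5-ene | C=C[C@@H](O[Si](C)(C)C(C)(C)C)C[C@@](C)(O[Si](CC)(CC)CC)CO[Si](CC)(CC)CC | intermediate
29 | (2R,4S)-4-{[tert-butyl(dimethyl)silyl]oxy}-2-methyl-2-[(triethylsilyl)oxy]hex-5-enal | C=C[C@@H](O[Si](C)(C)C(C)(C)C)C[C@@](C)(O[Si](CC)(CC)CC)C=O | intermediate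
30 | 3-({[tert-butyl(diphenyl)silyl]oxy}methyl)-5-[(2R,4S)-4-{[tert-butyl(dimethyl)silyl]oxy}-1-hydroxy-2-methyl-2-[(triethylsilyl)oxy]hex-5-en-1-yl]-4-[(1S)-3-{[(4-methoxybenzyl)oxy]methyl}-1-[(triethylsilyl)oxy]but-3-en-1-yl]furan-2(5H)-one (epimers at C8 and C9) | CC[Si](CC)(CC)O[C@H](C1=C(CO[Si](c2ccccc2)(c2ccccc2)C(C)(C)C)C(=O)OC1C(O)[C@](C)(O[Si](CC)(CC)CC)C[C@H](O[Si](C)(C)C(C)(C)C)C=C)CC(=C)COCc1ccc(OC)cc1 | intermediate
31 | (2S,6S,10R)-2-[(tert-butyldimethylsilyl)oxy]-13-[(tert-butyldiphenylsilyl)oxy]-9-hydroxy-15-[(4-methoxybenzyl)oxy]-6,10-bis[(triethylsilyl)oxy]germacra-3,7(11)-dien-12,8-olide (3E, ring carbons cis; epimers at C8 and C9) | CC[Si](CC)(CC)O[C@H]1C/C(COCc3ccc(OC)cc3)=C\[C@@H](O[Si](C)(C)C(C)(C)C)C[C@@](C)(O[Si](CC)(CC)CC)C(O)C2OC(=O)C(CO[Si](c3ccccc3)(c3ccccc3)C(C)(C)C)=C21 | intermediate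
32 | 9-O-methanesulfonate of 31 (not isolated) | CC[Si](CC)(CC)O[C@H]1C/C(COCc3ccc(OC)cc3)=C\[C@@H](O[Si](C)(C)C(C)(C)C)C[C@@](C)(O[Si](CC)(CC)CC)C(OS(C)(=O)=O)C2OC(=O)C(CO[Si](c3ccccc3)(c3ccccc3)C(C)(C)C)=C21 | intermediate
33 | (2S,6S,10R)-2-[(tert-butyldimethylsilyl)oxy]-13-[(tert-butyldiphenylsilyl)oxy]-15-[(4-methoxybenzyl)oxy]-6,10-bis[(triethylsilyl)oxy]germacra-3,7(11),8-trien-12,8-olide (3E,8E) | CC[Si](CC)(CC)O[C@H]1C/C(COCc3ccc(OC)cc3)=C\[C@@H](O[Si](C)(C)C(C)(C)C)C[C@@](C)(O[Si](CC)(CC)CC)/C=C2/OC(=O)C(CO[Si](c3ccccc3)(c3ccccc3)C(C)(C)C)=C21 | intermediate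
34 | (2S,6S,10R)-2-[(tert-butyldimethylsilyl)oxy]-13-[(tert-butyldiphenylsilyl)oxy]-6-hydroxy-15-[(4-methoxybenzyl)oxy]-10-[(triethylsilyl)oxy]germacra-3,7(11),8-trien-12,8-olide | O[C@H]1C/C(COCc3ccc(OC)cc3)=C\[C@@H](O[Si](C)(C)C(C)(C)C)C[C@@](C)(O[Si](CC)(CC)CC)/C=C2/OC(=O)C(CO[Si](c3ccccc3)(c3ccccc3)C(C)(C)C)=C21 | intermediate
35 | angelic acid, (2Z)-2-methylbut-2-enoic acid | C/C=C(/C)C(=O)O | starting material
36 | (2Z)-2-methylbut-2-enoic 2,4,6-trichlorobenzoic anhydride (not isolated) | C/C=C(/C)C(=O)OC(=O)c1c(Cl)cc(Cl)cc1Cl | intermediate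
37 | (2S,6S,10R)-6-(angeloyloxy)-2-[(tert-butyldimethylsilyl)oxy]-13-[(tert-butyldiphenylsilyl)oxy]-15-[(4-methoxybenzyl)oxy]-10-[(triethylsilyl)oxy]germacra-3,7(11),8-trien-12,8-olide | C/C=C(/C)C(=O)O[C@H]1C/C(COCc3ccc(OC)cc3)=C\[C@@H](O[Si](C)(C)C(C)(C)C)C[C@@](C)(O[Si](CC)(CC)CC)/C=C2/OC(=O)C(CO[Si](c3ccccc3)(c3ccccc3)C(C)(C)C)=C21 | intermediate
38 | (2S,6S,10R)-6-(angeloyloxy)-2,10,13-trihydroxy-15-[(4-methoxybenzyl)oxy]germacra-3,7(11),8-trien-12,8-olide | C/C=C(/C)C(=O)O[C@H]1C/C(COCc3ccc(OC)cc3)=C\[C@@H](O)C[C@@](C)(O)/C=C2/OC(=O)C(CO)=C21 | intermediate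
39 | (2S,6S,10R)-2,13-diacetoxy-6-(angeloyloxy)-10-hydroxy-15-[(4-methoxybenzyl)oxy]germacra-3,7(11),8-trien-12,8-olide | C/C=C(/C)C(=O)O[C@H]1C/C(COCc3ccc(OC)cc3)=C\[C@@H](OC(C)=O)C[C@@](C)(O)/C=C2/OC(=O)C(COC(C)=O)=C21 | intermediate
40 | (2S,6S,10R)-2,13-diacetoxy-6-(angeloyloxy)-10,15-dihydroxygermacra-3,7(11),8-trien-12,8-olide (CNP0165707.1) | C/C=C(/C)C(=O)O[C@H]1C/C(CO)=C\[C@@H](OC(C)=O)C[C@@](C)(O)/C=C2/OC(=O)C(COC(C)=O)=C21 | target

## Summary

Total step count: 28.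
Longest linear sequence: 19 steps (6 → 40; steps 3–13 and 21–28).

Three steps most likely to fail:

Step 22 (ring-closing metathesis to a ten-membered ring with a trisubstituted alkene; oligomerisation or no closure).

Step 23 (elimination; wrong C8=C9 geometry or retro-aldol cleavage). Fallback: thermodynamic instead of kinetic control of the alkene geometry. Setting out from 31, if the mesylate collapses to the (8Z)-isomer of 33 (C10 syn to the lactone oxygen) F1, this isomer is equilibrated by reversible thiyl-radical addition (PhSSPh, hν, benzene) or triplet-sensitised irradiation, and the less strained ring-cis isomer 33 is collected; the route is rejoined at 33.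

Step 21 (vinylogous Mukaiyama aldol between a hindered α-quaternary aldehyde and a 3,4-disubstituted silyloxyfuran). Fallback: nucleophile activation instead of electrophile activation. Setting out from butenolide 20 (21 is skipped), deprotonation with LiHMDS (THF, −78 °C) gives the lithium furan-2-olate of 20 F2, which adds through C5 (C3 is blocked) to aldehyde 29 in a direct vinylogous aldol addition; NH4Cl quench returns the route at 30.

Further compounds
F1 | step 23 | (8Z)-isomer of 33 (C10 syn to the lactone oxygen) | CC[Si](CC)(CC)O[C@H]1C/C(COCc3ccc(OC)cc3)=C\[C@@H](O[Si](C)(C)C(C)(C)C)C[C@@](C)(O[Si](CC)(CC)CC)/C=C2\OC(=O)C(CO[Si](c3ccccc3)(c3ccccc3)C(C)(C)C)=C21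
F2 | step 21 | lithium furan-2-olate of 20 | CC[Si](CC)(CC)O[C@H](c1coc(O[Li])c1CO[Si](c1ccccc1)(c1ccccc1)C(C)(C)C)CC(=C)COCc1ccc(OC)cc1
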